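Target was the thing to catch in this flask. The alder run, which is this very flask followed so far, showed it at 48.7% after 2.00 min and down to 9.6% after 40.0 min.

- alder: starting material 0.15 M; reagent 0.30 M; the very flask that is asked about, followed so far
- flask: starting material 0.15 M; reagent 0.300 M; time 2.0 h

alder run (percent of the starting material charged)

| time / min | target / % |
|---|---|
| 0.417 | 39.0 |
| 2.00 | 48.7 |
| 8.00 | 41.2 |
| 40.0 | 9.6 |

(readings scatter by 0.5 percentage points)

- amounts and yields of target count crystals too
- given per volume of solution although it is solid: crystals
- steps that have been proposed: starting material + reagent <-> target; starting material + reagent -> isomer of the product; crystals <-> target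

* when, up to 2.0 h, the flask holds most target, in min
* the amount of target, in percent of the starting material charged, at that time

So I put the top near the reading at 2.00 min, but the fall was what I could reckon. The rise to 39.0% in 0.417 min ran far faster than the later fall, so I treated free starting material as a small steady trickle. What target gave back was shared between re-forming target and going to isomer of the product, and as both branches take reagent, [reagent] cancelled and target should sink first-order. But the fall between the middle readings ran at 0.0279 min⁻¹, and crystals might have been holding target up there. I therefore used the last two readings for the tail constant, a pseudo-first-order constant: the logarithm of their ratio over the time between them, 0.0455 min⁻¹, which is faster than the earlier fall. Carried from the last reading to 2.0 h, it gave 0.252% target.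

The forecast, “an estimate, not a fit”, said 49.5% at 1.5 min. The flask gave 48.9% at 1.70 min.

    starting material + reagent ⇌ target (K = 79.5 L mol⁻¹, k = 0.124 L mol⁻¹ s⁻¹)
    starting material + reagent → isomer of the product (k = 0.110 L mol⁻¹ s⁻¹)
    crystals ⇌ target, rate k3*(cs3 - [target]) while solid is left; crystals form when [target] > cs3 (solubility = 0.0510 M, k = 0.0509 s⁻¹)

At that top 14.1% stood as crystals, counted in target, beside 48.2% isomer of the product, and at 2.00 h the flask held 0.332% target against my 0.252%. The neighbour charged with 0.037 M of starting material, 8.11 equiv of reagent, reached 49.7%. The tail constant, run from that top over the whole 2.0 h, gave it 0.211%, and it ended with 0.289% target.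

The earlier runs and the new flask are simulated with made-up constants; the scatter is artificial.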